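**Retrosynthetic overview**
- The target comes from its tris-MOM ether, which is cut at the enone Cα–Cβ bond: a Claisen–Schmidt aldol condensation joins the ring A methyl ketone (2,4-bis(MOM-oxy)-3,5-diprenylacetophenone) to 4-(MOM-oxy)benzaldehyde (ring B).
- The two prenyl groups on ring A come from allyl groups by double cross-metathesis with 2-methylbut-2-ene.
- The allyl groups come from two rounds of 4-O-allylation and aromatic Claisen rearrangement on 2,4-dihydroxyacetophenone (C3 first, then C5).
- No ring is formed: both benzene rings are bought, and the only stereo element, the E alkene, is set in the condensation.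

Assumption: the target is achiral (no stereocentre), so "single enantiomer" is read as the single (E)-alkene isomer shown.

**Step 1**
Reactants: 1 1-(2,4-dihydroxyphenyl)ethanone (2,4-dihydroxyacetophenone)
Product: 2 1-[2-hydroxy-4-(prop-2-enyloxy)phenyl]ethanone
Conditions: allyl bromide (1.1 equiv), K2CO3 (1.5 equiv), acetone, reflux, 8 h
Reagents that add atoms: allyl bromide, C=CCBr
Why: Williamson ether synthesis in which the 2-OH is tied up in a hydrogen bond to the acetyl C=O, so the free, more acidic 4-OH is allylated selectively by SN2 and no stereocentre is formed.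

**Step 2**
Reactants: 2 1-[2-hydroxy-4-(prop-2-enyloxy)phenyl]ethanone
Product: 4 1-[2,4-dihydroxy-3-(prop-2-enyl)phenyl]ethanone, via ortho-dienone 3 (not isolated)
Conditions: PhNEt2, 210 °C, argon, 6 h
Reagents that add atoms: none
Why: Aromatic Claisen rearrangement ([3,3]-sigmatropic shift then tautomerisation) that goes mainly to C3 because chelation of the 2-OH to the ketone fixes the C3–C4 bond as the more olefinic one; any C5 isomer converges on the same diallyl compound in step 4, and the transient sp3 centre of the dienone is erased on re-aromatisation.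

**Step 3**
Reactants: 4 1-[2,4-dihydroxy-3-(prop-2-enyl)phenyl]ethanone
Product: 5 1-[2-hydroxy-3-(prop-2-enyl)-4-(prop-2-enyloxy)phenyl]ethanone
Conditions: allyl bromide (1.2 equiv), K2CO3 (1.5 equiv), acetone, reflux, 12 h
Reagents that add atoms: allyl bromide, C=CCBr
Why: Second Williamson etherification, again selective for the non-chelated 4-OH over the hydrogen-bonded 2-OH.

**Step 4**
Reactants: 5 1-[2-hydroxy-3-(prop-2-enyl)-4-(prop-2-enyloxy)phenyl]ethanone
Product: 7 1-[2,4-dihydroxy-3,5-di(prop-2-enyl)phenyl]ethanone, via ortho-dienone 6 (not isolated)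
Conditions: PhNEt2, 210 °C, argon, 6 h
Reagents that add atoms: none
Why: Second aromatic Claisen rearrangement, in which C5 is the only free ortho position of the 4-allyloxy group, so the [3,3] shift and re-aromatisation can give only the 3,5-diallyl pattern.

**Step 5**
Reactants: 7 1-[2,4-dihydroxy-3,5-di(prop-2-enyl)phenyl]ethanone
Product: 8 1-[2,4-bis(methoxymethoxy)-3,5-di(prop-2-enyl)phenyl]ethanone
Conditions: NaH (2.4 equiv), DMF, 0 °C; then MOMCl (2.6 equiv), 0 °C to rt
Reagents that add atoms: chloromethyl methyl ether (MOMCl), COCCl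
Why: O-alkylation of the preformed bis-phenoxide with the small, highly reactive MOMCl caps both the hindered 4-OH and the chelated 2-OH as base-stable acetals for the later aldol step.

**Step 6**
Reactants: 8 1-[2,4-bis(methoxymethoxy)-3,5-di(prop-2-enyl)phenyl]ethanone
Product: 9 1-[2,4-bis(methoxymethoxy)-3,5-bis(3-methylbut-2-enyl)phenyl]ethanone
Conditions: second-generation Grubbs catalyst (H2IMes)(PCy3)Cl2Ru=CHPh (5 mol %), 2-methylbut-2-ene/CH2Cl2 (1:1), 40 °C, sealed tube, 16 h
Reagents that add atoms: 2-methylbut-2-ene, CC=C(C)C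
Why: Olefin cross-metathesis of each terminal allyl group with a large excess of 2-methylbut-2-ene exchanges =CH2 for =C(CH3)2 with loss of volatile propene, giving the trisubstituted prenyl alkene, which has no E/Z isomers.

**Step 7**
Reactants: 10 4-hydroxybenzaldehyde
Product: 11 4-(methoxymethoxy)benzaldehyde
Conditions: MOMCl (1.3 equiv), K2CO3 (2 equiv), acetone, 0 °C to rt, 6 h
Reagents that add atoms: chloromethyl methyl ether (MOMCl), COCCl
Why: Williamson-type O-alkylation of the acidic para-formyl phenol masks it so that it cannot form a deactivated phenoxide-aldehyde in the condensation.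

**Step 8**
Reactants: 9 1-[2,4-bis(methoxymethoxy)-3,5-bis(3-methylbut-2-enyl)phenyl]ethanone; 11 4-(methoxymethoxy)benzaldehyde (1.2 equiv)
Product: 13 (E)-1-[2,4-bis(methoxymethoxy)-3,5-bis(3-methylbut-2-enyl)phenyl]-3-[4-(methoxymethoxy)phenyl]prop-2-en-1-one, via aldol adduct 12 (not isolated)
Conditions: KOH (50% aq, 5 equiv), EtOH, 0 °C to rt, 36 h
Reagents that add atoms: none
Why: Claisen–Schmidt (crossed aldol) condensation in which the methyl ketone enolate adds to the non-enolisable aldehyde and the β-hydroxy ketone dehydrates by E1cB to the conjugated enone, the reversible elimination giving the thermodynamically favoured E alkene.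

**Step 9**
Reactants: 13 (E)-1-[2,4-bis(methoxymethoxy)-3,5-bis(3-methylbut-2-enyl)phenyl]-3-[4-(methoxymethoxy)phenyl]prop-2-en-1-one
Product: 14 (E)-1-[2,4-dihydroxy-3,5-bis(3-methylbut-2-enyl)phenyl]-3-(4-hydroxyphenyl)prop-2-en-1-one (target)
Conditions: HCl (1.25 M in MeOH), rt to 40 °C, about 3 h, monitored by TLC; NaHCO3 quench
Reagents that add atoms: none
Why: Acid-catalysed acetal exchange (transacetalisation with methanol) removes the three MOM groups under conditions mild and short enough to leave the prenyl alkenes and the E enone untouched.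

**Compound list**
1 | 1-(2,4-dihydroxyphenyl)ethanone | CC(=O)c1ccc(O)cc1O | starting material
2 | 1-[2-hydroxy-4-(prop-2-enyloxy)phenyl]ethanone | CC(=O)c1ccc(OCC=C)cc1O | intermediate
3 | 4-acetyl-5-hydroxy-6-(prop-2-enyl)cyclohexa-2,4-dien-1-one (racemic, not isolated) | CC(=O)C1=C(O)C(CC=C)C(=O)C=C1 | intermediate
4 | 1-[2,4-dihydroxy-3-(prop-2-enyl)phenyl]ethanone | CC(=O)c1ccc(O)c(CC=C)c1O | intermediate
5 | 1-[2-hydroxy-3-(prop-2-enyl)-4-(prop-2-enyloxy)phenyl]ethanone | CC(=O)c1ccc(OCC=C)c(CC=C)c1O | intermediate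
6 | 4-acetyl-3-hydroxy-2,6-di(prop-2-enyl)cyclohexa-2,4-dien-1-one (racemic, not isolated) | CC(=O)C1=CC(CC=C)C(=O)C(CC=C)=C1O | intermediate
7 | 1-[2,4-dihydroxy-3,5-di(prop-2-enyl)phenyl]ethanone | CC(=O)c1cc(CC=C)c(O)c(CC=C)c1O | intermediate
8 | 1-[2,4-bis(methoxymethoxy)-3,5-di(prop-2-enyl)phenyl]ethanone | CC(=O)c1cc(CC=C)c(OCOC)c(CC=C)c1OCOC | intermediate
9 | 1-[2,4-bis(methoxymethoxy)-3,5-bis(3-methylbut-2-enyl)phenyl]ethanone | CC(=O)c1cc(CC=C(C)C)c(OCOC)c(CC=C(C)C)c1OCOC | intermediate
10 | 4-hydroxybenzaldehyde | O=Cc1ccc(O)cc1 | starting material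
11 | 4-(methoxymethoxy)benzaldehyde | COCOc1ccc(C=O)cc1 | intermediate
12 | 1-[2,4-bis(methoxymethoxy)-3,5-bis(3-methylbut-2-enyl)phenyl]-3-hydroxy-3-[4-(methoxymethoxy)phenyl]propan-1-one (racemic, not isolated) | COCOc1ccc(C(O)CC(=O)c2cc(CC=C(C)C)c(OCOC)c(CC=C(C)C)c2OCOC)cc1 | intermediate
13 | (E)-1-[2,4-bis(methoxymethoxy)-3,5-bis(3-methylbut-2-enyl)phenyl]-3-[4-(methoxymethoxy)phenyl]prop-2-en-1-one | COCOc1ccc(/C=C/C(=O)c2cc(CC=C(C)C)c(OCOC)c(CC=C(C)C)c2OCOC)cc1 | intermediate
14 | (E)-1-[2,4-dihydroxy-3,5-bis(3-methylbut-2-enyl)phenyl]-3-(4-hydroxyphenyl)prop-2-en-1-one | CC(C)=CCc1cc(C(=O)/C=C/c2ccc(O)cc2)c(O)c(CC=C(C)C)c1O | target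

**Totals**
Total step count: 9. Longest linear sequence: 8 steps (1 → 2 → 4 → 5 → 7 → 8 → 9 → 13 → 14); the aldehyde branch is one step (10 → 11).

**Three steps most likely to fail, with fallbacks**

Step 9 (global MOM removal). The risk is acid-induced cyclisation of an ortho-prenyl phenol to a 2,2-dimethylchroman. The fallback sets out from 8 and comes back at 14, so that the prenyl groups are never exposed to acid. Compound 8 is condensed with 11 (KOH, EtOH, rt) through the β-hydroxy ketone 1-[2,4-bis(methoxymethoxy)-3,5-di(prop-2-enyl)phenyl]-3-hydroxy-3-[4-(methoxymethoxy)phenyl]propan-1-one F4 (not isolated) to give (E)-1-[2,4-bis(methoxymethoxy)-3,5-di(prop-2-enyl)phenyl]-3-[4-(methoxymethoxy)phenyl]prop-2-en-1-one F5. The MOM groups are then removed with methanolic HCl while only acid-robust allyl groups are present, giving (E)-1-[2,4-dihydroxy-3,5-di(prop-2-enyl)phenyl]-3-(4-hydroxyphenyl)prop-2-en-1-one F6. Finally, cross-metathesis of F6 with excess 2-methylbut-2-ene and second-generation Grubbs catalyst (H2IMes)(PCy3)Cl2Ru=CHPh in CH2Cl2 at 40 °C gives 14 directly; the hindered, electron-poor chalcone alkene is expected to stay inert.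

Step 6 (double cross-metathesis). The risks are incomplete conversion to mono-prenyl material, crotyl by-products and alkene isomerisation. The fallback sets out from 1 and comes back at 9 by cross-coupling instead of Claisen rearrangement and metathesis. Compound 1 is iodinated with I2/HIO3 in aqueous EtOH at 40 °C to give 1-(2,4-dihydroxy-3,5-diiodophenyl)ethanone F1. This is protected with NaH/MOMCl in DMF to give 1-[3,5-diiodo-2,4-bis(methoxymethoxy)phenyl]ethanone F2. A double Stille coupling of F2 with tributyl(3-methylbut-2-enyl)stannane (CC(C)=CC[Sn](CCCC)(CCCC)CCCC), using the zerovalent palladium catalyst Pd(PPh3)4 in DMF at 95 °C, then gives 9; the chief uncertainty is linear versus branched coupling of the prenyl group.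

Step 8 (Claisen–Schmidt condensation). The risks are sluggish enolisation of the hindered, electron-rich ketone, retro-aldol or Cannizzaro loss of the aldehyde, and Michael addition to the product. The fallback sets out from 9 (with 11) and comes back at 13 by a directed aldol with separate elimination. Compound 9 is deprotonated with LiN(iPr)2 in THF at −78 °C, 11 is added, and the cold quench allows the β-hydroxy ketone 12 to be isolated. Treatment with MsCl/Et3N in CH2Cl2 at 0 °C gives 3-[2,4-bis(methoxymethoxy)-3,5-bis(3-methylbut-2-enyl)phenyl]-1-[4-(methoxymethoxy)phenyl]-3-oxopropyl methanesulfonate F3. On addition of DBU at rt, F3 undergoes E1cB elimination to the E enone 13.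

**Further compounds**
F1 | step 6 | 1-(2,4-dihydroxy-3,5-diiodophenyl)ethanone | CC(=O)c1cc(I)c(O)c(I)c1O
F2 | step 6 | 1-[3,5-diiodo-2,4-bis(methoxymethoxy)phenyl]ethanone | CC(=O)c1cc(I)c(OCOC)c(I)c1OCOC
F3 | step 8 | 3-[2,4-bis(methoxymethoxy)-3,5-bis(3-methylbut-2-enyl)phenyl]-1-[4-(methoxymethoxy)phenyl]-3-oxopropyl methanesulfonate (racemic) | COCOc1ccc(C(CC(=O)c2cc(CC=C(C)C)c(OCOC)c(CC=C(C)C)c2OCOC)OS(C)(=O)=O)cc1
F4 | step 9 | 1-[2,4-bis(methoxymethoxy)-3,5-di(prop-2-enyl)phenyl]-3-hydroxy-3-[4-(methoxymethoxy)phenyl]propan-1-one (racemic, not isolated) | COCOc1ccc(C(O)CC(=O)c2cc(CC=C)c(OCOC)c(CC=C)c2OCOC)cc1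
F5 | step 9 | (E)-1-[2,4-bis(methoxymethoxy)-3,5-di(prop-2-enyl)phenyl]-3-[4-(methoxymethoxy)phenyl]prop-2-en-1-one | COCOc1ccc(/C=C/C(=O)c2cc(CC=C)c(OCOC)c(CC=C)c2OCOC)cc1
F6 | step 9 | (E)-1-[2,4-dihydroxy-3,5-di(prop-2-enyl)phenyl]-3-(4-hydroxyphenyl)prop-2-en-1-one | C=CCc1cc(C(=O)/C=C/c2ccc(O)cc2)c(O)c(CC=C)c1O
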